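Chamigrane numbering is used: ring B = C1–C6 (C2 Cl, C3 CH3/OH, C6 spiro), ring A = C6–C11 (C7=C14H2, C9 OH, C10 Br, C11 Me2). Ring B is disconnected at C4–C5 and C2–C3 into a spiro-cyclobutanone (C6, C1, C2=O, C5) and a propyne unit (C3, C4). The key step exploits the quaternary spiro atom C6, whose two ring-B arms C1H2 and C5H2 are enantiotopic in the achiral spiro[3.5]nonenone precursor. A chiral nickel(0) catalyst inserts a silylpropyne into one C2–CH2 bond, which closes ring B and fixes C6 in one operation. C3, C2, C10 and C9 are then set in relay from C6.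

Key step: step 6

Remark: the ligand antipode that gives the required C6 configuration in step 6 must be found by experiment (both antipodes are available). The R/S label of C6 changes along the route only because CIP priorities change; its spatial arrangement stays constant.

Step 1
Reactants: 1 4-oxoisophorone
Product: 2 4-oxoisophorone 4-ethylene ketal (7,9,9-trimethyl-1,4-dioxaspiro[4.5]dec-6-en-8-one)
Conditions: HOCH2CH2OH, p-TsOH (cat.), toluene, Dean–Stark, reflux
Reagents that add atoms: ethylene glycol (OCCO)
Why: Acid-catalysed ketalisation should take place only at the less hindered carbonyl (future C9), because the other carbonyl is flanked by CMe2 and C(CH3)=.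

Step 2
Reactants: 2 4-oxoisophorone 4-ethylene ketal
Product: 3 7,9,9-trimethyl-8-methylene-1,4-dioxaspiro[4.5]dec-6-ene
Conditions: Ph3PCH3Br, KOtBu, toluene, 100 °C
Reagents that add atoms: methyltriphenylphosphonium bromide (C[P+](c1ccccc1)(c1ccccc1)c1ccccc1.[Br-])
Why: Wittig methylenation under the forcing conditions used for hindered ketones should work because this carbonyl has no alpha-hydrogen and cannot be lost by enolisation.

Step 3
Reactants: 3 7,9,9-trimethyl-8-methylene-1,4-dioxaspiro[4.5]dec-6-ene
Product: 4 racemic 1,1-dichloro-5,9,9-trimethylspiro[3.5]non-5-ene-2,7-dione 7-ethylene ketal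
Conditions: Cl3CCOCl, Zn–Cu, Et2O/DME, rt
Reagents that add atoms: trichloroacetyl chloride (O=C(Cl)C(Cl)(Cl)Cl)
Why: In the ketene–alkene [2+2] cycloaddition the ketene carbonyl carbon bonds to the terminal CH2 and CCl2 to the allyl-stabilised inner carbon of the more reactive 1,1-disubstituted alkene, and the racemic spiro centre formed here disappears in step 4.

Step 4
Reactants: 4 racemic dichlorocyclobutanone
Product: 5 5,9,9-trimethylspiro[3.5]non-5-ene-2,7-dione 7-ethylene ketal (achiral)
Conditions: Zn dust, NH4Cl, MeOH, rt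
Reagents that add atoms: none
Why: Zinc-mediated reductive dechlorination of alpha,alpha-dichlorocyclobutanones is standard, and these near-neutral conditions should leave the ketal intact.

Step 5
Reactants: 6 1-propynylmagnesium bromide; 7 benzylchlorodimethylsilane
Product: 8 benzyldimethyl(prop-1-yn-1-yl)silane
Conditions: THF, 0 °C to rt
Reagents that add atoms: none
Why: Silylation of an alkynyl Grignard reagent gives an internal alkyne whose silyl group steers the regiochemistry in step 6 and is fluoride-labile in step 7.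

Step 6
Reactants: 5 spiro-cyclobutanone; 8 benzyldimethyl(prop-1-yn-1-yl)silane
Product: 9 (6S)-4-(benzyldimethylsilyl)chamigra-3,7-diene-2,9-dione 9-ethylene ketal
Conditions: Ni(cod)2 (10 mol %), BINOL-derived bis(1-phenylethyl)amine phosphoramidite L* (20 mol %), 8 (1.5 equiv), toluene, 90 °C
Reagents that add atoms: none
Why: Proposed new method: Ni(0)L* binds the alkyne and the strained C2=O of 5 and couples them oxidatively to an oxanickelacyclopentene (new C2–C3 bond, with the silyl-bearing carbon C4 on nickel as in nickel-catalysed aldehyde–silylalkyne couplings), beta-carbon elimination then cleaves one C2–CH2 bond to a seven-membered nickelacycle, and C(sp2)–C(sp3) reductive elimination forms C4–C5. The closest known reactions are the Ni(cod)2/PCy3-catalysed intermolecular alkyne insertion into 3,3-disubstituted cyclobutanones (racemic) and the nickel/phosphoramidite-catalysed enantioselective intramolecular alkene insertion into prochiral cyclobutanones, so the new element is selection between enantiotopic C–C bonds in the intermolecular mode. Ring B closes as a formal [4+2] two-carbon ring expansion, the closing event being reductive elimination from the seven-membered metallacycle. The only new stereocentre, C6, is defined by which enantiotopic CH2–C(O) bond migrates to nickel, and the ligand must control this because 5 has a time-averaged mirror plane through ring A. The step needs three selectivities: regioselectivity, secured by the bulky silyl group; chemoselectivity for the cyclobutanone, secured by ring strain, the ketal at C9 and the hindered trisubstituted C7=C8; and suppression of alkyne oligomerisation, secured by using an internal silylalkyne.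

Step 7
Reactants: 9 silyl dienone ketal
Product: 11 (6R)-chamigra-3,7-diene-2,9-dione, via desilylated ketal 10 (not isolated)
Conditions: TBAF (wet), THF, 0 °C to rt; then 1 M HCl, rt
Reagents that add atoms: water (O)
Why: Fluoride-triggered debenzylation and ipso-protodesilylation of the benzyldimethylsilyl alkene, followed by acid hydrolysis of the ketal, should free C4–H and the C9 ketone without touching C6.

Step 8
Reactants: 11 (6R)-chamigra-3,7-diene-2,9-dione
Product: 13 (3R,6R)-3-hydroxychamigr-7-ene-2,9-dione, via hydroperoxide 12 (not isolated)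
Conditions: Mn(dpm)3 (cat.), PhSiH3, O2 (1 atm), iPrOH/CH2Cl2, 0 °C; then P(OEt)3
Reagents that add atoms: dioxygen (O=O)
Why: In this Mukaiyama-type hydrogen-atom-transfer alpha-hydroxylation of an enone, H adds to the unhindered beta-CH (C4) of ring B faster than to the fully substituted C7 of ring A, and O2 traps the C3 radical axially on the face of ring B opposite to axial C7 (C11 equatorial), which sets 3R.

Step 9
Reactants: 13 ketol
Product: 14 (2R,3R,6R)-2,3-dihydroxychamigr-7-en-9-one (trans-diaxial diol)
Conditions: Me4NBH(OAc)3, MeCN/AcOH, −20 °C to rt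
Reagents that add atoms: none
Why: In the Saksena–Evans hydroxyl-directed reduction only the ketone next to C3–OH is reduced, with hydride delivered from the C3–O face to give the trans-diol; the enone is spared, and the C2 centre is erased again in step 11.

Step 10
Reactants: 14 trans-diol
Product: 16 cesium 2-O-oxalate of 14, via methyl oxalate 15 (not isolated)
Conditions: ClC(O)CO2Me, Et3N, DMAP (cat.), CH2Cl2, 0 °C; then CsOH (1.0 equiv, aq), THF, 0 °C
Reagents that add atoms: methyl chlorooxoacetate (COC(=O)C(=O)Cl); cesium hydroxide ([Cs+].[OH-])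
Why: Only the secondary hydroxyl is acylated by the small, very reactive acid chloride, and the activated methyl ester is saponified selectively by one equivalent of base.

Step 11
Reactants: 16 cesium oxalate
Product: 17 (2S,3R,6R)-2-chloro-3-hydroxychamigr-7-en-9-one (Cl equatorial; cis to C3–OH)
Conditions: [Ir(dF(CF3)ppy)2(dtbbpy)]PF6 (1 mol %), Cl3CCO2Et, DME/DMF, blue LEDs, rt
Reagents that add atoms: ethyl trichloroacetate (CCOC(=O)C(Cl)(Cl)Cl)
Why: In this photoredox radical deoxychlorination of a cesium oxalate, oxidation and loss of two CO2 give the C2 radical, which should abstract Cl on the face opposite to syn-axial C7 (2S); this avoids an SN2 reaction next to fully substituted C3 and epoxide formation by the anti-periplanar C3 oxygen.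

Step 12
Reactants: 17 chlorohydrin enone
Product: 19 (2S,3R,6S,10S)-10-bromo-2-chloro-3-(trimethylsilyloxy)chamigr-7-en-9-one, via bis-silyl ether 18 (not isolated)
Conditions: LDA (2.3 equiv), THF, −78 °C; TMSCl, −78 to 0 °C; then NBS, THF, −78 °C
Reagents that add atoms: chlorotrimethylsilane (C[Si](C)(C)Cl); N-bromosuccinimide (O=C1CCC(=O)N1Br)
Why: Kinetic alpha'-deprotonation of the enone (as with isophorone), O-silylation and bromination of the cross-conjugated silyl dienol ether place Br at C10, where it settles equatorial; the wanted 10S epimer (Br syn to C1) needs the ring-A half-chair with C5 pseudoaxial, for which ring B offers only a weak bias (see risks).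

Step 13
Reactants: 19 bromo enone
Product: 20 (2S,3R,6S,10S)-10-bromo-2-chloro-3,9-bis(trimethylsilyloxy)chamigra-7(14),8-diene
Conditions: TMSOTf, Et3N, CH2Cl2, 0 °C to rt
Reagents that add atoms: trimethylsilyl triflate (C[Si](C)(C)OS(=O)(=O)C(F)(F)F)
Why: Soft enolisation under equilibrating conditions should remove an accessible C14 proton rather than the shielded C10–H and give the linearly conjugated dienol ether (as with steroidal 4-en-3-ones), which installs C7=C14 and freezes C10.

Step 14
Reactants: 20 dienol ether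
Product: 23 (2S,3R,6S,9R,10S)-10-bromo-2-chlorochamigr-7(14)-ene-3,9-diol (CNP0121782.1), via bromo ketone 21 (not isolated), via silyl ether 22 (not isolated)
Conditions: NaBH4, MeOH/THF, −20 to 0 °C; then 0.5 M citric acid, MeOH, 0 °C
Reagents that add atoms: none
Why: This deconjugative reduction follows the principle of the dienol acetate/borohydride reduction of steroidal enones: methanolysis of the enol silane, kinetic protonation at C8 and immediate reduction of the beta,gamma-enone. Hydride attacks equatorially because the axial C11 methyl blocks the axial path, giving the axial 9R alcohol cis to Br, and the mild acid work-up removes the tertiary TMS ether.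

Compound list
1 | 4-oxoisophorone (2,6,6-trimethylcyclohex-2-ene-1,4-dione) | CC1=CC(=O)CC(C)(C)C1=O | starting material
2 | 7,9,9-trimethyl-1,4-dioxaspiro[4.5]dec-6-en-8-one | CC1=CC2(CC(C)(C)C1=O)OCCO2 | intermediate
3 | 7,9,9-trimethyl-8-methylene-1,4-dioxaspiro[4.5]dec-6-ene | C=C1C(C)=CC2(CC1(C)C)OCCO2 | intermediate
4 | racemic 1,1-dichloro-5,9,9-trimethylspiro[3.5]non-5-ene-2,7-dione 7-ethylene ketal | O=C1CC2(C(C)=CC3(CC2(C)C)OCCO3)C1(Cl)Cl | intermediate
5 | 5,9,9-trimethylspiro[3.5]non-5-ene-2,7-dione 7-ethylene ketal (achiral) | O=C1CC2(C1)C(C)=CC3(CC2(C)C)OCCO3 | intermediate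
6 | 1-propynylmagnesium bromide | CC#C[Mg]Br | starting material
7 | benzylchlorodimethylsilane | C[Si](C)(Cl)Cc1ccccc1 | starting material
8 | benzyldimethyl(prop-1-yn-1-yl)silane | CC#C[Si](C)(C)Cc1ccccc1 | intermediate
9 | (6S)-4-(benzyldimethylsilyl)chamigra-3,7-diene-2,9-dione 9-ethylene ketal | CC1=CC3(OCCO3)CC(C)(C)[C@]12CC([Si](C)(C)Cc3ccccc3)=C(C)C(=O)C2 | intermediate
10 | (6R)-chamigra-3,7-diene-2,9-dione 9-ethylene ketal | CC1=CC3(OCCO3)CC(C)(C)[C@]12CC=C(C)C(=O)C2 | intermediate
11 | (6R)-chamigra-3,7-diene-2,9-dione | CC1=CC(=O)CC(C)(C)[C@]12CC=C(C)C(=O)C2 | intermediate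
12 | (3R,6R)-3-hydroperoxychamigr-7-ene-2,9-dione | CC1=CC(=O)CC(C)(C)[C@]12CC[C@@](C)(OO)C(=O)C2 | intermediate
13 | (3R,6R)-3-hydroxychamigr-7-ene-2,9-dione | CC1=CC(=O)CC(C)(C)[C@]12CC[C@@](C)(O)C(=O)C2 | intermediate
14 | (2R,3R,6R)-2,3-dihydroxychamigr-7-en-9-one | CC1=CC(=O)CC(C)(C)[C@]12CC[C@@](C)(O)[C@H](O)C2 | intermediate
15 | 2-O-(methoxyoxalyl) derivative of 14 | CC1=CC(=O)CC(C)(C)[C@]12CC[C@@](C)(O)[C@H](OC(=O)C(=O)OC)C2 | intermediate
16 | cesium 2-O-oxalate of 14 | CC1=CC(=O)CC(C)(C)[C@]12CC[C@@](C)(O)[C@H](OC(=O)C(=O)[O-])C2.[Cs+] | intermediate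
17 | (2S,3R,6R)-2-chloro-3-hydroxychamigr-7-en-9-one | CC1=CC(=O)CC(C)(C)[C@]12CC[C@@](C)(O)[C@@H](Cl)C2 | intermediate
18 | (2S,3R,6S)-2-chloro-3,9-bis(trimethylsilyloxy)chamigra-7,9-diene | CC1=CC(O[Si](C)(C)C)=CC(C)(C)[C@]12CC[C@@](C)(O[Si](C)(C)C)[C@@H](Cl)C2 | intermediate
19 | (2S,3R,6S,10S)-10-bromo-2-chloro-3-(trimethylsilyloxy)chamigr-7-en-9-one | CC1=CC(=O)[C@@H](Br)C(C)(C)[C@]12CC[C@@](C)(O[Si](C)(C)C)[C@@H](Cl)C2 | intermediate
20 | (2S,3R,6S,10S)-10-bromo-2-chloro-3,9-bis(trimethylsilyloxy)chamigra-7(14),8-diene | C=C1C=C(O[Si](C)(C)C)[C@@H](Br)C(C)(C)[C@]12CC[C@@](C)(O[Si](C)(C)C)[C@@H](Cl)C2 | intermediate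
21 | (2S,3R,6S,10S)-10-bromo-2-chloro-3-(trimethylsilyloxy)chamigr-7(14)-en-9-one | C=C1CC(=O)[C@@H](Br)C(C)(C)[C@]12CC[C@@](C)(O[Si](C)(C)C)[C@@H](Cl)C2 | intermediate
22 | 3-O-trimethylsilyl ether of 23 | C=C1C[C@@H](O)[C@@H](Br)C(C)(C)[C@]12CC[C@@](C)(O[Si](C)(C)C)[C@@H](Cl)C2 | intermediate
23 | (2S,3R,6S,9R,10S)-10-bromo-2-chlorochamigr-7(14)-ene-3,9-diol | C=C1C[C@@H](O)[C@@H](Br)C(C)(C)[C@]12CC[C@@](C)(O)[C@@H](Cl)C2 | target

Total step count: 14. Longest linear sequence: 13 (steps 1–4 and 6–14).

Steps most likely to fail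

1. Step 6 (Proposed new method). The ligand may discriminate poorly between the two enantiotopic C2–CH2 bonds, reductive elimination at neopentyl C5 may be slow, and alkyne oligomerisation may compete. The fallback uses known chemistry, sets out from 5 and returns at 11. Compound 5 is transketalised with (R,R)-hydrobenzoin (PPTS, benzene, Dean–Stark) to the C2-symmetric chiral ketal F1. The known achiral Ni(cod)2/PCy3 alkyne insertion with 8 should then give the spiroenone F2 and its C6 epimer F3 as diastereomers that can be separated by chromatography or crystallisation. The conditions of step 7 (TBAF, then aqueous HCl) remove both the silyl group and the auxiliary from F2 and give 11.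

2. Step 12. Facial selection at C10 may be poor: once C2 is sp3, the axial hydrogens at C2 and C4 flank the C7 methyl group equally, so neither ring-A half-chair is preferred. The fallback sets out from 13 and returns at 20. It brominates earlier, on ketol 13, where C2 is trigonal. The C7 methyl group can then lean only toward C2, C1 becomes pseudo-equatorial on ring A, and the equatorial bromide is the 10S epimer.
   - LDA (2.3 equiv)/TMSCl gives the bis-silyl ether F4; the C3 alkoxide next to C2=O and the syn-axial oxygen should disfavour enolisation toward C1.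
   - NBS followed by citric acid gives the bromo ketol F5.
   - Me4NBH(OAc)3 gives the bromo diol F6.
   - Acylation gives the methyl oxalate F7, and one equivalent of CsOH gives the cesium oxalate F8.
   - Photoredox chlorination as in step 11 gives the bromo chlorohydrin enone F9.
   - TMSOTf/Et3N silylates both oxygens of F9 and delivers 20.

3. Step 11. Acylation of the crowded axial alcohol in the preceding step may be slow, and the C2 radical may abstract hydrogen or take up chlorine from the wrong face. The fallback sets out from 9 and returns at 17. It installs chlorine first by polar allylic substitution and oxygen second.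
   - DIBAL (−78 °C) attacks C2=O of 9 from the face opposite to C7 and gives the allylic alcohol F10.
   - Appel chlorination proceeds with inversion, the silyl group at C4 blocking SN2' attack and keeping ring B unsymmetrical, and gives the allylic chloride F11.
   - mCPBA epoxidises the vinylsilane on the face opposite to C7 and gives the epoxysilane F12.
   - TBAF protodesilylates with retention to the epoxide F13.
   - LiAlH4 opens the epoxide at C4 in the trans-diaxial sense to the ketal chlorohydrin F14, and aqueous HCl gives 17.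

Further compounds
F1 | step 6 | (R,R)-hydrobenzoin ketal of the spiro-cyclobutanone | O=C1CC2(C1)C(C)=CC3(CC2(C)C)O[C@H](c4ccccc4)[C@@H](c4ccccc4)O3
F2 | step 6 | 4-silyl spirodienone (R,R)-hydrobenzoin ketal with C6 configured as in 9 | CC1=CC3(O[C@H](c4ccccc4)[C@@H](c4ccccc4)O3)CC(C)(C)[C@]12CC([Si](C)(C)Cc3ccccc3)=C(C)C(=O)C2
F3 | step 6 | C6 epimer of F2 | CC1=CC3(O[C@H](c4ccccc4)[C@@H](c4ccccc4)O3)CC(C)(C)[C@@]12CC([Si](C)(C)Cc3ccccc3)=C(C)C(=O)C2
F4 | step 12 | 3,9-bis(trimethylsilyloxy)chamigra-7,9-dien-2-one | CC1=CC(O[Si](C)(C)C)=CC(C)(C)[C@]12CC[C@@](C)(O[Si](C)(C)C)C(=O)C2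
F5 | step 12 | 10-bromo-3-hydroxychamigr-7-ene-2,9-dione | CC1=CC(=O)[C@@H](Br)C(C)(C)[C@]12CC[C@@](C)(O)C(=O)C2
F6 | step 12 | 10-bromo-2,3-dihydroxychamigr-7-en-9-one (trans-diol) | CC1=CC(=O)[C@@H](Br)C(C)(C)[C@]12CC[C@@](C)(O)[C@H](O)C2
F7 | step 12 | 2-O-(methoxyoxalyl) derivative of F6 | CC1=CC(=O)[C@@H](Br)C(C)(C)[C@]12CC[C@@](C)(O)[C@H](OC(=O)C(=O)OC)C2
F8 | step 12 | cesium 2-O-oxalate of F6 | CC1=CC(=O)[C@@H](Br)C(C)(C)[C@]12CC[C@@](C)(O)[C@H](OC(=O)C(=O)[O-])C2.[Cs+]
F9 | step 12 | 10-bromo-2-chloro-3-hydroxychamigr-7-en-9-one | CC1=CC(=O)[C@@H](Br)C(C)(C)[C@]12CC[C@@](C)(O)[C@@H](Cl)C2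
F10 | step 11 | 4-silyl-2-hydroxychamigra-3,7-dien-9-one ethylene ketal | CC1=CC3(OCCO3)CC(C)(C)[C@]12CC([Si](C)(C)Cc3ccccc3)=C(C)[C@H](O)C2
F11 | step 11 | 4-silyl-2-chlorochamigra-3,7-dien-9-one ethylene ketal | CC1=CC3(OCCO3)CC(C)(C)[C@]12CC([Si](C)(C)Cc3ccccc3)=C(C)[C@@H](Cl)C2
F12 | step 11 | 3,4-epoxy-4-silyl-2-chlorochamigr-7-en-9-one ethylene ketal | CC1=CC3(OCCO3)CC(C)(C)[C@]12C[C@@]4([Si](C)(C)Cc3ccccc3)O[C@@]4(C)[C@@H](Cl)C2
F13 | step 11 | 3,4-epoxy-2-chlorochamigr-7-en-9-one ethylene ketal | CC1=CC3(OCCO3)CC(C)(C)[C@]12C[C@H]4O[C@@]4(C)[C@@H](Cl)C2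
F14 | step 11 | 2-chloro-3-hydroxychamigr-7-en-9-one ethylene ketal | CC1=CC3(OCCO3)CC(C)(C)[C@]12CC[C@@](C)(O)[C@@H](Cl)C2
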